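**Assumption:** the SMILES is (2R,3R), i.e. 2,3‑cis: (−)‑epiafzelechin 3‑O‑gallate.

## Retrosynthetic overview
1. Target 16 comes from hydrogenolysis of the hexa‑O‑benzyl gallate 15. Ring O1–C2 is closed last by a photochemical cation‑radical SNAr of the C2 benzylic OH on the tris(benzyloxy)phenyl A‑ring. C2 is not touched, so the threo 1,2‑diol relationship becomes 2,3‑cis.
2. 15 comes from regioselective C3 galloylation of diol 12, which comes from acetonide 11.
3. C4–C4a forms by aryl‑cuprate alkylation of iodide 10. C2–ArB forms by Ni/photoredox decarboxylative arylation of the acid from 2,3‑O‑isopropylidene‑D‑erythronolactone (4).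
4. C3 comes from 4. C2 is set trans to it in the arylation.
5. Rings are formed in this order: dioxolane (from the pool, removed later), then the two arene attachments, then the pyran ring.

## Route

**Step 1**
Reactants: 1 phloroglucinol; 2 benzyl bromide
Product: 3 1,3,5‑tris(benzyloxy)benzene
Conditions: BnBr (3.6 equiv), K2CO3, KI (cat.), acetone, reflux
Reagents that add atoms: BnBr, BrCc1ccccc1
Why: Williamson O‑benzylation gives the symmetric A‑ring precursor, so either ortho OBn can later serve as the leaving group.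

**Step 2**
Reactants: 4 2,3‑O‑isopropylidene‑D‑erythronolactone; 5 CsOH·H2O
Product: 6 cesium (4R,5R)‑5‑(hydroxymethyl)‑2,2‑dimethyl‑1,3‑dioxolane‑4‑carboxylate
Conditions: CsOH·H2O (1.0 equiv), H2O/MeOH 1:1, rt, 1 h; lyophilise (no acidification)
Reagents that add atoms: CsOH, [Cs+].[OH-]
Why: Lactone saponification leaves the acetonide and both stereocentres intact, and isolating the salt avoids relactonisation.

**Step 3**
Reactants: 6; 7 1‑(benzyloxy)‑4‑bromobenzene
Product: 8 [(4R,5R)‑5‑(4‑benzyloxyphenyl)‑2,2‑dimethyl‑1,3‑dioxolan‑4‑yl]methanol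
Conditions: Ir[dF(CF3)ppy]2(dtbbpy)PF6 (1 mol%), NiCl2·glyme (10 mol%), dtbbpy (15 mol%), DMF, blue LEDs, rt, 24 h
Reagents that add atoms: 7, Brc1ccc(OCc2ccccc2)cc1
Why: Photoredox/Ni decarboxylative arylation (MacMillan type) makes the α‑oxy dioxolanyl radical, and ArNi captures it trans to the neighbouring CH2OH. This sets C2 as R, gives the trans‑dioxolane (threo diol), and leaves C3 (R) untouched.

**Step 4**
Reactants: 8; 9 iodine
Product: 10 (4S,5R)‑4‑(iodomethyl)‑5‑(4‑benzyloxyphenyl)‑2,2‑dimethyl‑1,3‑dioxolane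
Conditions: I2, PPh3, imidazole, THF, 0 °C to rt
Reagents that add atoms: I2, II
Why: Appel/Garegg–Samuelsson iodination of a primary alcohol, with no stereocentre involved.

**Step 5**
Reactants: 10; 3 (as ArLi)
Product: 11 (4R,5R)‑4‑(4‑benzyloxyphenyl)‑5‑[2,4,6‑tris(benzyloxy)benzyl]‑2,2‑dimethyl‑1,3‑dioxolane
Conditions: 3 + n‑BuLi (THF, 0 °C, 2 h); then CuI (−40 °C); then 10, −40 °C to rt, 16 h
Reagents that add atoms: 3 (the aryl group), c1(OCc2ccccc2)cc(OCc2ccccc2)cc(OCc2ccccc2)c1. n‑BuLi and CuI leave no atoms in the product.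
Why: Ortho‑lithiation between two OBn groups followed by cuprate SN2 alkylation of the primary iodide forms C4–C4a. C3 is not involved.

**Step 6**
Reactants: 11
Product: 12 (1R,2R)‑1‑[4‑(benzyloxy)phenyl]‑3‑[2,4,6‑tris(benzyloxy)phenyl]propane‑1,2‑diol
Conditions: 80% aq. AcOH, 45 °C, 6 h
Reagents that add atoms: none
Why: Acetal hydrolysis proceeds through the oxocarbenium at the CMe2 carbon, so the benzylic C2–O bond is not ionised and both centres are retained.

**Step 7**
Reactants: 12; 13 3,4,5‑tris(benzyloxy)benzoic acid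
Product: 14 (1R,2R)‑1‑[4‑(benzyloxy)phenyl]‑3‑[2,4,6‑tris(benzyloxy)phenyl]‑1‑hydroxypropan‑2‑yl 3,4,5‑tris(benzyloxy)benzoate
Conditions: 13 (1.1 equiv) + (COCl)2, DMF (cat.), CH2Cl2, 0 °C to rt; then 12, pyridine, DMAP (0.1 equiv), CH2Cl2, −20 to 0 °C
Reagents that add atoms: none (the acyl group comes from 13 via its acid chloride)
Why: Acid‑chloride acylation at the less hindered, non‑benzylic C3–OH (assumed preferred, about 3:1, with the C2 regioisomer separable); C3 configuration is unchanged, and this ester blocks the competing 5‑ring closure in Step 8.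

**Step 8**
Reactants: 14
Product: 15 (2R,3R)‑5,7‑bis(benzyloxy)‑2‑[4‑(benzyloxy)phenyl]chroman‑3‑yl 3,4,5‑tris(benzyloxy)benzoate
Conditions: Mes‑Acr‑Me+ BF4− (5 mol%), 1,2‑dichloroethane (0.02 M), 427 nm LEDs, N2, 25 °C, 24 h
Reagents that add atoms: none (BnOH is lost)
Why: Proposed new method: the acridinium photocatalyst oxidises the most electron‑rich ring, the 1,3,5‑trialkoxyarene, to its radical cation, and the tethered C2–OH adds 6‑ring‑forming at the ortho ipso carbon bearing OBn. Back electron transfer and loss of BnOH re‑aromatise the ring, with no stereocentre involved, so C2 is retained and the threo diol becomes 2,3‑cis. The closest known reaction is Nicewicz cation‑radical‑accelerated SNAr, which displaces aryl OMe with azole or amine nucleophiles intermolecularly; here the nucleophile is an aliphatic alcohol, the leaving group is OBn, and the reaction closes a chroman ring.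

**Step 9**
Reactants: 15
Product: 16 target, (2R,3R)‑epiafzelechin 3‑O‑gallate
Conditions: H2 (1 atm), Pd(OH)2/C, THF/MeOH 1:1, rt, 12 h
Reagents that add atoms: none (only hydrogen is added)
Why: Global hydrogenolysis of the six benzyl ethers, as in EGCG syntheses, leaves the ester and the chroman C–O bonds intact and does not touch C2 or C3.

## Compound list
1 | phloroglucinol | Oc1cc(O)cc(O)c1 | starting material
2 | benzyl bromide | BrCc1ccccc1 | starting material (reagent)
3 | 1,3,5‑tris(benzyloxy)benzene | c1(OCc2ccccc2)cc(OCc2ccccc2)cc(OCc2ccccc2)c1 | intermediate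
4 | 2,3‑O‑isopropylidene‑D‑erythronolactone | O=C1OC[C@H]2OC(C)(C)O[C@@H]12 | starting material
5 | cesium hydroxide | [Cs+].[OH-] | starting material (reagent)
6 | cesium (4R,5R)‑5‑(hydroxymethyl)‑2,2‑dimethyl‑1,3‑dioxolane‑4‑carboxylate | OC[C@H]1OC(C)(C)O[C@H]1C(=O)[O-].[Cs+] | intermediate
7 | 1‑(benzyloxy)‑4‑bromobenzene | Brc1ccc(OCc2ccccc2)cc1 | starting material
8 | [(4R,5R)‑5‑(4‑benzyloxyphenyl)‑2,2‑dimethyl‑1,3‑dioxolan‑4‑yl]methanol | OC[C@H]1OC(C)(C)O[C@@H]1c1ccc(OCc2ccccc2)cc1 | intermediate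
9 | iodine | II | starting material (reagent)
10 | (4S,5R)‑4‑(iodomethyl)‑5‑(4‑benzyloxyphenyl)‑2,2‑dimethyl‑1,3‑dioxolane | IC[C@H]1OC(C)(C)O[C@@H]1c1ccc(OCc2ccccc2)cc1 | intermediate
11 | (4R,5R)‑4‑(4‑benzyloxyphenyl)‑5‑[2,4,6‑tris(benzyloxy)benzyl]‑2,2‑dimethyl‑1,3‑dioxolane | c1(C[C@H]2OC(C)(C)O[C@@H]2c2ccc(OCc3ccccc3)cc2)c(OCc2ccccc2)cc(OCc2ccccc2)cc1OCc1ccccc1 | intermediate
12 | (1R,2R)‑1‑[4‑(benzyloxy)phenyl]‑3‑[2,4,6‑tris(benzyloxy)phenyl]propane‑1,2‑diol | c1(C[C@@H](O)[C@H](O)c2ccc(OCc3ccccc3)cc2)c(OCc2ccccc2)cc(OCc2ccccc2)cc1OCc1ccccc1 | intermediate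
13 | 3,4,5‑tris(benzyloxy)benzoic acid | OC(=O)c1cc(OCc2ccccc2)c(OCc2ccccc2)c(OCc2ccccc2)c1 | starting material
14 | C3 tris(benzyloxy)benzoate of 12 | c1(C[C@@H](OC(=O)c2cc(OCc3ccccc3)c(OCc3ccccc3)c(OCc3ccccc3)c2)[C@H](O)c2ccc(OCc3ccccc3)cc2)c(OCc2ccccc2)cc(OCc2ccccc2)cc1OCc1ccccc1 | intermediate
15 | (2R,3R)‑hexa‑O‑benzyl‑epiafzelechin 3‑O‑gallate | O=C(O[C@@H]1Cc2c(OCc3ccccc3)cc(OCc3ccccc3)cc2O[C@@H]1c1ccc(OCc2ccccc2)cc1)c1cc(OCc2ccccc2)c(OCc2ccccc2)c(OCc2ccccc2)c1 | intermediate
16 | (2R,3R)‑epiafzelechin 3‑O‑gallate | O=C(O[C@@H]1Cc2c(O)cc(O)cc2O[C@@H]1c1ccc(O)cc1)c1cc(O)c(O)c(O)c1 | target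

**Total steps:** 9. **Longest linear sequence:** 8 (Steps 2–9).

## Three steps most likely to fail
1. **Step 8 (proposed new step, ring‑closing cation‑radical SNAr).** The risks are benzylic deprotonation or O–Bn fragmentation of the radical cation, and slow ipso attack.
   - Fallback (known chemistry): in Step 5 use 2‑bromo‑4,6‑bis(benzyloxy)phenyllithium (LDA ortho‑lithiation of 1‑bromo‑3,5‑bis(benzyloxy)benzene) in place of 3. Carry on through Steps 6 and 7, then close the ring by intramolecular Pd‑catalysed Buchwald–Hartwig C–O coupling of the C2 alcohol (Pd2(dba)3, RockPhos, K3PO4, toluene). This is retentive at C2, so the product is still cis.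
2. **Step 3 (decarboxylative arylation).** Trans‑diastereoselectivity and tolerance of the free CH2OH are assumed.
   - Fallback: convert the acid to its N‑hydroxyphthalimide ester and couple with 4‑BnOC6H4ZnCl under thermal Ni catalysis (decarboxylative Negishi coupling), a non‑photochemical radical route to 8.
3. **Step 5 (hindered cuprate alkylation).** The β‑oxygenated, β‑branched primary iodide is a sluggish SN2 electrophile for the bulky aryl nucleophile.
   - Fallback: oxidise 8 to the aldehyde (DMP), add ArA–Li (from 3), and deoxygenate the 2,4,6‑trialkoxybenzylic alcohol with Et3SiH/cat. TFA. This gives 11 by a different bond‑forming logic (carbonyl addition then ionic hydrogenation).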